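**Strategy.** Ring C (O1–C2–C3–C4–C4a–C8a) is disconnected at C2–C3. C2 is benzylic to the p-oxygenated ring B and bound to O1, so it is a latent oxocarbenium carbon. C3–OH/C4=O is an α-ketol, so it is a latent enediol. The 3-oxygen can therefore sit between C2 and C3 as a temporary ring member. The precursor is the enol silane of a seven-membered 2-aryl-1,3-benzodioxepin-5-one, a benzylidene acetal with no C–C link between its halves. Under chiral ion-pair catalysis C2–O3 ionises and C3 recloses on C2. This single 1,2-O→C shift contracts seven to six, forms C2–C3 and sets both stereocentres.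

Key step: step 7

Abbreviations: prenyl = 3-methylbut-2-en-1-yl; TBS = tert-butyldimethylsilyl; TES = triethylsilyl.
Remark: the sense of induction of the hydrogen-bond-donor catalyst in step 7 cannot be read from precedent; both catalyst enantiomers are accessible, and the one that opens the face of C2 leading to (2R) is meant.

Step 1
Reactants: 1 2',4',6'-trihydroxyacetophenone; 2 prenyl bromide (2.1 equiv)
Product: 3 1-(2,4,6-trihydroxy-3,5-diprenylphenyl)ethan-1-one
Conditions: KOH, H2O, 0 °C to rt
Reagents that add atoms: none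
Why: C-alkylation of an ambident phloroglucinolate (Friedel–Crafts-type C-prenylation in basic water), in which hydrogen bonding of water to the phenoxide oxygens steers the soft allylic bromide to the two free ring carbons, the third being blocked by the acetyl group.

Step 2
Reactants: 3 1-(2,4,6-trihydroxy-3,5-diprenylphenyl)ethan-1-one
Product: 4 1-[2,4-bis(TBS-oxy)-6-hydroxy-3,5-diprenylphenyl]ethan-1-one
Conditions: TBSCl (2.2 equiv), imidazole, DMF, 0 °C to rt
Reagents that add atoms: tert-butyldimethylsilyl chloride, CC(C)(C)[Si](C)(C)Cl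
Why: Selective O-silylation, in which the para-OH and one of the two equivalent ortho-OH groups react, after which the last OH is held in a strong hydrogen bond to the ketone and should stay free.

Step 3
Reactants: 4 1-[2,4-bis(TBS-oxy)-6-hydroxy-3,5-diprenylphenyl]ethan-1-one
Product: 5 1-[2,4-bis(TBS-oxy)-6-hydroxy-3,5-diprenylphenyl]-2-hydroxyethan-1-one
Conditions: KHMDS (2.2 equiv), THF, −78 °C; 2-(benzenesulfonyl)-3-phenyloxaziridine; AcOH quench at −78 °C
Reagents that add atoms: 2-(benzenesulfonyl)-3-phenyloxaziridine, O=S(=O)(c1ccccc1)N1OC1c1ccccc1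
Why: Electrophilic α-hydroxylation of a ketone enolate with an N-sulfonyloxaziridine, in which the phenoxide–enolate dianion attacks the oxaziridine oxygen at a temperature where prenyl alkenes and aryl silyl ethers are inert, and the cold acidic quench should forestall silyl migration to the new alkoxide.

Step 4
Reactants: 6 4-(TBS-oxy)benzaldehyde
Product: 7 4-(TBS-oxy)benzaldehyde dimethyl acetal
Conditions: HC(OMe)3, PPTS (cat.), MeOH, rt
Reagents that add atoms: trimethyl orthoformate, COC(OC)OC
Why: Acid-catalysed acetalisation with an orthoester as water scavenger, under an acid mild enough for the aryl silyl ether.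

Step 5
Reactants: 5 1-[2,4-bis(TBS-oxy)-6-hydroxy-3,5-diprenylphenyl]-2-hydroxyethan-1-one; 7 4-(TBS-oxy)benzaldehyde dimethyl acetal
Product: 8 rac-6,8-bis(TBS-oxy)-2-[4-(TBS-oxy)phenyl]-7,9-diprenyl-4H-1,3-benzodioxepin-5-one
Conditions: PPTS (10 mol %), toluene, 5 Å MS, 60 °C
Reagents that add atoms: none
Why: Transacetalisation, in which exchange at the primary hydroxyl gives a mixed acetal whose oxocarbenium ion is trapped by the neighbouring phenol, removal of methanol drives closure of the seven-membered ring, and the racemic acetal carbon is of no consequence because step 7 erases it.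

Step 6
Reactants: 8 rac-6,8-bis(TBS-oxy)-2-[4-(TBS-oxy)phenyl]-7,9-diprenyl-4H-1,3-benzodioxepin-5-one
Product: 9 rac-6,8-bis(TBS-oxy)-2-[4-(TBS-oxy)phenyl]-7,9-diprenyl-5-(TES-oxy)-2H-1,3-benzodioxepine
Conditions: TESCl, KHMDS, THF, −78 °C (internal quench); filtration through Et3N-deactivated silica
Reagents that add atoms: triethylsilyl chloride, CC[Si](Cl)(CC)CC
Why: Kinetic enolisation and O-silylation (silyl enol ether formation), in which the ring CH2 is the only enolisable position and the ring fixes the alkene geometry.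

Step 7
Reactants: 9 rac-6,8-bis(TBS-oxy)-2-[4-(TBS-oxy)phenyl]-7,9-diprenyl-5-(TES-oxy)-2H-1,3-benzodioxepine
Product: 11 (2R,3R)-5,7-bis(TBS-oxy)-2-[4-(TBS-oxy)phenyl]-6,8-diprenyl-3-(TES-oxy)chroman-4-one, via ring-opened oxocarbenium triflate 10 (not isolated)
Conditions: chiral 2-arylpyrrolidine squaramide (10 mol %), TESOTf (10 mol %), MTBE (0.01 M), −78 °C; Et3N quench
Reagents that add atoms: none
Why: Proposed new method: the squaramide-bound TESOTf silylates an acetal oxygen of 9 and ionises it reversibly, which erases the racemic acetal centre; loss of O3 gives the B-ring-stabilised aryloxycarbenium ion 10, whose own (E)-bis(silyloxy)alkene attacks C2 through C3 and hands TES+ from O4 back to triflate, so that O3 leaves the ring and the net 1,2-O→C shift contracts the seven-membered acetal to the six-membered pyranone (ionisation at O1 is unproductive and reverts). The closest known reaction types are the Petasis–Ferrier rearrangement of cyclic enol acetals and the hydrogen-bond-donor/silyl triflate co-catalysed enantioselective Mukaiyama aldol addition of enol silanes to aryl acetals; the intramolecular, ring-contracting 1,2 version has not been shown. The pyranone closes in a 6-(enolendo)-endo-trig mode. C2 is set by the catalyst, which holds the triflate by hydrogen bonds and the flat cation by cation–π contact so that only one face of C2 is open, and C3 is set relative to C2 by a half-chair transition state with ring B and OTES pseudo-equatorial, which is also the thermodynamically preferred 2,3-trans arrangement. The step needs C3, not C4 or a prenyl alkene, as the nucleophile: attack through C3 leaves the charge on C4 next to OTES and the electron-rich ring A and gives the six-membered ring, attack through C4 would build a quaternary centre in a five-membered ring, and the bis(silyloxy)alkene is far more nucleophilic than a trisubstituted alkene. A racemic background reaction through free TESOTf is held down by −78 °C, the ethereal solvent and high dilution.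

Step 8
Reactants: 11 (2R,3R)-5,7-bis(TBS-oxy)-2-[4-(TBS-oxy)phenyl]-6,8-diprenyl-3-(TES-oxy)chroman-4-one
Product: 12 6,8-diprenylaromadendrin, (2R,3R)-3,5,7-trihydroxy-2-(4-hydroxyphenyl)-6,8-diprenylchroman-4-one
Conditions: Et3N·3HF, THF/MeCN, 0 °C to rt
Reagents that add atoms: none
Why: Fluoride-mediated cleavage of all four Si–O bonds in a weakly acidic buffer, which avoids base (opening of ring C, epimerisation) and strong acid (cyclisation of prenyl phenols to chromans), so C2 and C3 should stay untouched.

**Compound list**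
1 | 2',4',6'-trihydroxyacetophenone | CC(=O)c1c(O)cc(O)cc1O | starting material
2 | prenyl bromide (1-bromo-3-methylbut-2-ene) | CC(C)=CCBr | starting material
3 | 1-(2,4,6-trihydroxy-3,5-diprenylphenyl)ethan-1-one | CC(=O)c1c(O)c(CC=C(C)C)c(O)c(CC=C(C)C)c1O | intermediate
4 | 1-[2,4-bis(TBS-oxy)-6-hydroxy-3,5-diprenylphenyl]ethan-1-one | CC(=O)c1c(O)c(CC=C(C)C)c(O[Si](C)(C)C(C)(C)C)c(CC=C(C)C)c1O[Si](C)(C)C(C)(C)C | intermediate
5 | 1-[2,4-bis(TBS-oxy)-6-hydroxy-3,5-diprenylphenyl]-2-hydroxyethan-1-one | O=C(CO)c1c(O)c(CC=C(C)C)c(O[Si](C)(C)C(C)(C)C)c(CC=C(C)C)c1O[Si](C)(C)C(C)(C)C | intermediate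
6 | 4-(tert-butyldimethylsilyloxy)benzaldehyde | O=Cc1ccc(O[Si](C)(C)C(C)(C)C)cc1 | starting material
7 | 4-(tert-butyldimethylsilyloxy)benzaldehyde dimethyl acetal | COC(OC)c1ccc(O[Si](C)(C)C(C)(C)C)cc1 | intermediate
8 | rac-6,8-bis(TBS-oxy)-2-[4-(TBS-oxy)phenyl]-7,9-diprenyl-4H-1,3-benzodioxepin-5-one | CC(C)=CCc1c(O[Si](C)(C)C(C)(C)C)c(CC=C(C)C)c2c(c1O[Si](C)(C)C(C)(C)C)C(=O)COC(c1ccc(O[Si](C)(C)C(C)(C)C)cc1)O2 | intermediate
9 | rac-6,8-bis(TBS-oxy)-2-[4-(TBS-oxy)phenyl]-7,9-diprenyl-5-(TES-oxy)-2H-1,3-benzodioxepine | CC(C)=CCc1c(O[Si](C)(C)C(C)(C)C)c(CC=C(C)C)c2c(c1O[Si](C)(C)C(C)(C)C)C(O[Si](CC)(CC)CC)=COC(c1ccc(O[Si](C)(C)C(C)(C)C)cc1)O2 | intermediate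
10 | {2-[(E)-1,2-bis(TES-oxy)ethenyl]-3,5-bis(TBS-oxy)-4,6-diprenylphenyl}[4-(TBS-oxy)benzylidene]oxonium triflate | CC(C)=CCc1c(O[Si](C)(C)C(C)(C)C)c(CC=C(C)C)c([O+]=Cc2ccc(O[Si](C)(C)C(C)(C)C)cc2)c(c1O[Si](C)(C)C(C)(C)C)/C(O[Si](CC)(CC)CC)=C\O[Si](CC)(CC)CC.[O-]S(=O)(=O)C(F)(F)F | intermediate
11 | (2R,3R)-5,7-bis(TBS-oxy)-2-[4-(TBS-oxy)phenyl]-6,8-diprenyl-3-(TES-oxy)chroman-4-one | CC(C)=CCc1c(O[Si](C)(C)C(C)(C)C)c(CC=C(C)C)c2c(c1O[Si](C)(C)C(C)(C)C)C(=O)[C@H](O[Si](CC)(CC)CC)[C@@H](c1ccc(O[Si](C)(C)C(C)(C)C)cc1)O2 | intermediate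
12 | 6,8-diprenylaromadendrin, (2R,3R) | CC(C)=CCc1c(O)c(CC=C(C)C)c2c(c1O)C(=O)[C@H](O)[C@@H](c1ccc(O)cc1)O2 | target

**Total step count:** 8. **Longest linear sequence:** 7 (steps 1, 2, 3, 5, 6, 7, 8; step 4 is a one-step side branch).

**Steps most likely to fail**

1. Step 7 (Proposed new method).
   - What may go wrong: ionisation without C–C bond formation (return, or loss of the enol silane back to the ketone), a racemic background reaction through free silyl triflate, or poor facial selectivity at C2.
   - Fallback with known chemistry, setting out from 3 and coming back at 12: exhaustive protection of 3 (MOMCl, NaH, DMF) should give the tris(methoxymethyl) ether F1. Claisen–Schmidt condensation with commercial 4-(methoxymethoxy)benzaldehyde (KOH, EtOH) should give the (E)-chalcone F2. Juliá–Colonna epoxidation (poly-L-leucine, urea–H2O2, DBU, THF) is a nucleophilic epoxidation, so it leaves the prenyl groups alone and should give the (2R,3S)-epoxy ketone F3. HCl in MeOH then removes the four MOM groups, and a freed ortho-OH opens the epoxide at the benzylic carbon with inversion (6-endo-tet) to give 12.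

2. Step 5.
   - What may go wrong: an unfavourable equilibrium for closing the seven-membered mixed aryl/alkyl acetal, formation of open or oligomeric acetals, or acid-induced cyclisation of the free phenol onto its ortho-prenyl group.
   - Fallback, setting out from 5 and 6 and coming back at 8: reductive etherification of aldehyde 6 with the primary hydroxyl of 5 (Et3SiH, cat. FeCl3, MeCN) should give the 4-(TBS-oxy)benzyl ether F4. Anhydrous DDQ (4 Å MS, CH2Cl2, 0 °C) then oxidises the electron-rich benzylic C–H to the oxocarbenium ion, which the neighbouring phenol traps irreversibly to give 8 (oxidative benzylidene acetal formation). This is kinetic rather than equilibrium control.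

3. Step 3.
   - What may go wrong: addition of the unhindered methyl ketone enolate to the sulfonimine by-product, over-oxidation, or migration of the ortho silyl group to the new alkoxide.
   - Fallback, setting out from 4 and coming back at 5: soft enolisation with chlorocatecholborane and 2,6-lutidine and trapping of the boron enolate with TEMPO (2 equiv) should give the α-(2,2,6,6-tetramethylpiperidin-1-yloxy) ketone F5. This is a radical-type aminoxylation that forms no alkoxide and no imine. Zn/AcOH then cleaves the N–O bond to give 5.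

**Further compounds**
F1 | step 7 | 1-[2,4,6-tris(methoxymethoxy)-3,5-diprenylphenyl]ethan-1-one | CC(=O)c1c(OCOC)c(CC=C(C)C)c(OCOC)c(CC=C(C)C)c1OCOC
F2 | step 7 | (E)-3-[4-(methoxymethoxy)phenyl]-1-[2,4,6-tris(methoxymethoxy)-3,5-diprenylphenyl]prop-2-en-1-one | COCOc1ccc(/C=C/C(=O)c2c(OCOC)c(CC=C(C)C)c(OCOC)c(CC=C(C)C)c2OCOC)cc1
F3 | step 7 | {(2R,3S)-3-[4-(methoxymethoxy)phenyl]oxiran-2-yl}[2,4,6-tris(methoxymethoxy)-3,5-diprenylphenyl]methanone | O=C(c1c(OCOC)c(CC=C(C)C)c(OCOC)c(CC=C(C)C)c1OCOC)[C@@H]1O[C@H]1c1ccc(OCOC)cc1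
F4 | step 5 | 1-[2,4-bis(TBS-oxy)-6-hydroxy-3,5-diprenylphenyl]-2-{[4-(TBS-oxy)phenyl]methoxy}ethan-1-one | CC(C)=CCc1c(O[Si](C)(C)C(C)(C)C)c(CC=C(C)C)c(O)c(c1O[Si](C)(C)C(C)(C)C)C(=O)COCc1ccc(O[Si](C)(C)C(C)(C)C)cc1
F5 | step 3 | 1-[2,4-bis(TBS-oxy)-6-hydroxy-3,5-diprenylphenyl]-2-(2,2,6,6-tetramethylpiperidin-1-yloxy)ethan-1-one | CC1(C)CCCC(C)(C)N1OCC(=O)c1c(O)c(CC=C(C)C)c(O[Si](C)(C)C(C)(C)C)c(CC=C(C)C)c1O[Si](C)(C)C(C)(C)C
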